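The plan cuts the target back to its C2-symmetric tetraphenol, 7,7'-methylenebis(isochroman-6,8-diol). One half of it is dehydrogenated at C1 only in the last step. In each half the C8 hydroxyl stands ortho to ring-fusion carbon C8a, which carries the C1H2–O2 ether of the pyran ring. That pattern is the signature of a gold-catalysed furan–yne phenol synthesis. A twofold cycloisomerisation therefore forms C4a–C8a and C7–C8 twice and closes both benzene and both pyran rings at once. Its precursor is a bis(2-furyl)methane whose furans bear 3-benzyloxy, 4-methyl and a threo 3-(propargyloxy)butan-2-yl chain at C5. Benzyl on O6 allows neutral hydrogenolysis later.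

Key step: step 8

Assumption: the quinone methide half is treated as the C8-oxo/C6-hydroxy tautomer of the target structure, which should interconvert freely with the C6-oxo/C8-hydroxy form. Isochroman numbering is used for both halves and for the precursor atoms that become them.

Step 1
Reactants: 1 3-methyltetronic acid
Product: 2 4-(benzyloxy)-3-methylfuran-2(5H)-one
Conditions: BnOH (1.5 equiv), p-TsOH·H2O (5 mol %), toluene, reflux, Dean–Stark trap
Reagents that add atoms: benzyl alcohol, OCc1ccccc1
Why: Acid-catalysed vinylogous Fischer esterification of the enolic C4–OH with azeotropic removal of water should give the thermodynamically preferred 4-alkoxybutenolide, and benzyl makes the later furan non-volatile and cleavable by hydrogenolysis.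

Step 2
Reactants: 2 4-(benzyloxy)-3-methylfuran-2(5H)-one
Product: 4 3-(benzyloxy)-4-methylfuran, via lactol 3 (not isolated)
Conditions: i-Bu2AlH (1.2 equiv), CH2Cl2, −78 °C; aq. KNa tartrate; then PPTS (cat.), 4 Å MS, CH2Cl2, rt
Reagents that add atoms: none
Why: Partial lactone reduction stops at the aluminium lactolate at −78 °C, and the freed lactol loses water under trace acid because the enol ether expels the hydroxyl and aromatisation follows (butenolide-to-furan reduction).

Step 3
Reactants: 4 3-(benzyloxy)-4-methylfuran; 5 (2S,3S)-2,3-epoxybutane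
Product: 9 (2S,3R)-3-[4-(benzyloxy)-3-methyl-5-(trimethylsilyl)furan-2-yl]butan-2-ol, via 2-lithiofuran 6 (not isolated), via 2-silylfuran 7 (not isolated), via 5-lithio-2-silylfuran 8 (not isolated)
Conditions: n-BuLi (1.05 equiv), THF, −78 °C; Me3SiCl (1.05 equiv), −78 → 0 °C; n-BuLi (1.1 equiv), 0 °C; then −78 °C, 5 (1.5 equiv), BF3·OEt2 (1.5 equiv); aq. NaHCO3
Reagents that add atoms: chlorotrimethylsilane, C[Si](C)(C)Cl; (2S,3S)-2,3-epoxybutane (5), C[C@@H]1O[C@H]1C
Why: Directed lithiation takes the C–H next to the benzyloxy group first, silylation blocks it, the second lithiation can then only take the remaining α-C–H (n-BuLi rather than s- or t-BuLi spares the benzylic OCH2), and the BF3-assisted SN2 opening of the C2-symmetric trans-epoxide goes with inversion, which sets the furyl-bearing carbon (later C4) as R and leaves the carbinol carbon (later C3) as S, the erythro alcohol.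

Step 4
Reactants: 9 (2S,3R)-3-[4-(benzyloxy)-3-methyl-5-(trimethylsilyl)furan-2-yl]butan-2-ol
Product: 10 (2R,3R)-3-[4-(benzyloxy)-3-methyl-5-(trimethylsilyl)furan-2-yl]butan-2-yl 4-nitrobenzoate
Conditions: 4-O2NC6H4CO2H, PPh3, DIAD (added last, slowly), toluene, 0 °C → rt
Reagents that add atoms: 4-nitrobenzoic acid, O=C(O)c1ccc(cc1)[N+](=O)[O-]
Why: Mitsunobu reaction in which 4-nitrobenzoate, the usual acid for hindered secondary alcohols, displaces the alkoxyphosphonium group by SN2 and so inverts the carbinol carbon from S to R, turning the erythro into the threo series.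

Step 5
Reactants: 10 (2R,3R)-3-[4-(benzyloxy)-3-methyl-5-(trimethylsilyl)furan-2-yl]butan-2-yl 4-nitrobenzoate
Product: 11 (2R,3R)-3-[4-(benzyloxy)-3-methyl-5-(trimethylsilyl)furan-2-yl]butan-2-ol
Conditions: K2CO3 (0.2 equiv), MeOH, rt
Reagents that add atoms: none
Why: Base-catalysed transesterification cleaves the activated ester at the acyl carbon, so the alkyl C–O bond and both stereocentres stay untouched, and the furylsilane and benzyl ether are inert.

Step 6
Reactants: 11 (2R,3R)-3-[4-(benzyloxy)-3-methyl-5-(trimethylsilyl)furan-2-yl]butan-2-ol; 12 propargyl bromide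
Product: 13 {3-(benzyloxy)-4-methyl-5-[(2R,3R)-3-(prop-2-yn-1-yloxy)butan-2-yl]furan-2-yl}trimethylsilane
Conditions: NaH (1.3 equiv), THF–DMF, 0 °C; 12 (1.5 equiv), 0 °C → rt
Reagents that add atoms: propargyl bromide (12), C#CCBr
Why: Williamson ether synthesis in which the sodium alkoxide displaces bromide from the unhindered propargylic halide without breaking any bond to a stereocentre.

Step 7
Reactants: 13 {3-(benzyloxy)-4-methyl-5-[(2R,3R)-3-(prop-2-yn-1-yloxy)butan-2-yl]furan-2-yl}trimethylsilane (2 equiv); 14 dimethoxymethane (1 equiv)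
Product: 16 bis{3-(benzyloxy)-4-methyl-5-[(2R,3R)-3-(prop-2-yn-1-yloxy)butan-2-yl]furan-2-yl}methane, via methoxymethylfuran 15 (not isolated)
Conditions: Me3SiOTf (10 mol %), CH2Cl2, −40 → 0 °C; Et3N quench
Reagents that add atoms: dimethoxymethane (14), COCOC
Why: Friedel–Crafts alkylation with a formaldehyde acetal in which first the methoxymethyl cation and then the furfuryl cation from 15 attack the silyl-bearing carbon, the most nucleophilic site (enol-ether β-carbon, α to the ring oxygen, β-silicon-stabilised σ-complex), silicon leaves by ipso-substitution, the medium stays free of water and protic acid, and no oligomer can grow because the other α-position is blocked.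

Step 8
Reactants: 16 bis{3-(benzyloxy)-4-methyl-5-[(2R,3R)-3-(prop-2-yn-1-yloxy)butan-2-yl]furan-2-yl}methane
Product: 18 bis[(3R,4S)-6-(benzyloxy)-8-hydroxy-3,4,5-trimethylisochroman-7-yl]methane, via half-cyclised phenol 17 (not isolated)
Conditions: Ph3PAuNTf2 (10 mol %, 5 mol % per alkyne), 4 Å MS, CH2Cl2 (0.02 M), rt
Reagents that add atoms: none
Why: Cationic monovalent gold π-activates each terminal alkyne, and the furan carbon bearing the side chain attacks the internal alkyne carbon (6-exo-dig, bond C4a–C8a, pyran ring) to give a cyclopropyl gold carbenoid, which opens with rupture of the furan C–O bond to a C7 ketone conjugated to a C8 gold carbene. The ketone oxygen adds to C8, gold departs, and the oxepine so formed closes by 6π-electrocyclisation to the C7–C8 arene oxide (bond C7–C8, benzene ring). Ionisation of the C7–O bond and loss of the C8 hydrogen then deliver the C8 phenol. The closest known reaction is the gold-catalysed intramolecular furan–yne phenol synthesis of furyl propargyl ethers and amines, which gives 8-hydroxyisochromans and 8-hydroxytetrahydroisoquinolines; doing it twice in one molecule and on a fully substituted 3-alkoxyfuran stretches that scope. No stereocentre is created, and C3 and C4 lie outside the reacting π-system, so their configuration should be carried through. The hydroxyl must end on C8 and not on C7, which is secured because C8 is the only epoxide carbon that has a hydrogen, whereas opening towards the C6-alkoxy-stabilised cation is reversible and could continue only by a slow 1,2-shift of the bridge; the branching at C3 and C4 favours 6-exo closure over intermolecular reaction.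

Step 9
Reactants: 18 bis[(3R,4S)-6-(benzyloxy)-8-hydroxy-3,4,5-trimethylisochroman-7-yl]methane
Product: 19 7,7'-methylenebis[(3R,4S)-3,4,5-trimethylisochroman-6,8-diol]
Conditions: H2 (1 atm), Pd/C (10 wt %), EtOAc–EtOH, rt
Reagents that add atoms: none
Why: Catalytic hydrogenolysis cleaves the two aryl benzyl ethers under neutral conditions, while the cyclic C1–O2 ether of the electron-rich isochroman and the diarylmethane bridge react much more slowly at 1 atm.

Step 10
Reactants: 19 7,7'-methylenebis[(3R,4S)-3,4,5-trimethylisochroman-6,8-diol]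
Product: 20 dicitrinone I
Conditions: DDQ (0.9 equiv, slow addition), CH2Cl2–1,4-dioxane, 0 °C; unreacted 19 recycled
Reagents that add atoms: none
Why: DDQ dehydrogenation in which hydride is abstracted from C1–H, the position activated at once by O2, the para C6–OH and the ortho C8–OH, and the oxocarbenium ion loses the C8–OH proton to give the stabilised quinone methide, while a slight deficit of oxidant should keep the second half reduced.

Compound list
1 | 3-methyltetronic acid (4-hydroxy-3-methylfuran-2(5H)-one) | CC1=C(O)COC1=O | starting material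
2 | 4-(benzyloxy)-3-methylfuran-2(5H)-one | CC1=C(OCc2ccccc2)COC1=O | intermediate
3 | 4-(benzyloxy)-3-methyl-2,5-dihydrofuran-2-ol (lactol, both C2 epimers, not isolated) | CC1=C(OCc2ccccc2)COC1O | intermediate
4 | 3-(benzyloxy)-4-methylfuran | Cc1cocc1OCc2ccccc2 | intermediate
5 | (2S,3S)-2,3-epoxybutane | C[C@@H]1O[C@H]1C | starting material
6 | [3-(benzyloxy)-4-methylfuran-2-yl]lithium (not isolated) | [Li]c1occ(C)c1OCc2ccccc2 | intermediate
7 | [3-(benzyloxy)-4-methylfuran-2-yl]trimethylsilane (not isolated) | C[Si](C)(C)c1occ(C)c1OCc2ccccc2 | intermediate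
8 | [4-(benzyloxy)-3-methyl-5-(trimethylsilyl)furan-2-yl]lithium (not isolated) | [Li]c1oc([Si](C)(C)C)c(OCc2ccccc2)c1C | intermediate
9 | (2S,3R)-3-[4-(benzyloxy)-3-methyl-5-(trimethylsilyl)furan-2-yl]butan-2-ol (erythro) | Cc1c(OCc2ccccc2)c([Si](C)(C)C)oc1[C@H](C)[C@H](C)O | intermediate
10 | (2R,3R)-3-[4-(benzyloxy)-3-methyl-5-(trimethylsilyl)furan-2-yl]butan-2-yl 4-nitrobenzoate | Cc1c(OCc2ccccc2)c([Si](C)(C)C)oc1[C@H](C)[C@@H](C)OC(=O)c3ccc(cc3)[N+](=O)[O-] | intermediate
11 | (2R,3R)-3-[4-(benzyloxy)-3-methyl-5-(trimethylsilyl)furan-2-yl]butan-2-ol (threo) | Cc1c(OCc2ccccc2)c([Si](C)(C)C)oc1[C@H](C)[C@@H](C)O | intermediate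
12 | propargyl bromide | C#CCBr | starting material
13 | {3-(benzyloxy)-4-methyl-5-[(2R,3R)-3-(prop-2-yn-1-yloxy)butan-2-yl]furan-2-yl}trimethylsilane | Cc1c(OCc2ccccc2)c([Si](C)(C)C)oc1[C@H](C)[C@@H](C)OCC#C | intermediate
14 | dimethoxymethane | COCOC | starting material
15 | 3-(benzyloxy)-2-(methoxymethyl)-4-methyl-5-[(2R,3R)-3-(prop-2-yn-1-yloxy)butan-2-yl]furan (not isolated) | COCc1oc([C@H](C)[C@@H](C)OCC#C)c(C)c1OCc2ccccc2 | intermediate
16 | bis{3-(benzyloxy)-4-methyl-5-[(2R,3R)-3-(prop-2-yn-1-yloxy)butan-2-yl]furan-2-yl}methane | C(c1oc([C@H](C)[C@@H](C)OCC#C)c(C)c1OCc2ccccc2)c3oc([C@H](C)[C@@H](C)OCC#C)c(C)c3OCc4ccccc4 | intermediate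
17 | (3R,4S)-6-(benzyloxy)-7-({3-(benzyloxy)-4-methyl-5-[(2R,3R)-3-(prop-2-yn-1-yloxy)butan-2-yl]furan-2-yl}methyl)-3,4,5-trimethylisochroman-8-ol (not isolated) | C(c1c(OCc2ccccc2)c(C)c3c(c1O)CO[C@H](C)[C@H]3C)c4oc([C@H](C)[C@@H](C)OCC#C)c(C)c4OCc5ccccc5 | intermediate
18 | bis[(3R,4S)-6-(benzyloxy)-8-hydroxy-3,4,5-trimethylisochroman-7-yl]methane | C(c1c(OCc2ccccc2)c(C)c3c(c1O)CO[C@H](C)[C@H]3C)c4c(OCc5ccccc5)c(C)c6c(c4O)CO[C@H](C)[C@H]6C | intermediate
19 | 7,7'-methylenebis[(3R,4S)-3,4,5-trimethylisochroman-6,8-diol] | C(c1c(O)c(C)c2c(c1O)CO[C@H](C)[C@H]2C)c3c(O)c(C)c4c(c3O)CO[C@H](C)[C@H]4C | intermediate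
20 | dicitrinone I, (3R,4S)-7-{[(3R,4S)-6,8-dihydroxy-3,4,5-trimethylisochroman-7-yl]methyl}-6-hydroxy-3,4,5-trimethyl-3,4-dihydro-8H-isochromen-8-one | CC1=C2C(=CO[C@H](C)[C@H]2C)C(=O)C(Cc2c(O)c(C)c3c(c2O)CO[C@H](C)[C@H]3C)=C1O | target

Total step count: 10. Longest linear sequence: 10 steps (1 → 20). Compounds 5, 12 and 14 are bought in.

Steps most likely to fail

**Step 8.**
- **What may go wrong:** The benzyloxy group on the carbon that becomes C6 may stabilise the ring-opened cation long enough for proton loss. It may also favour a shift of the bridge after the arene oxide has opened towards C6. The first-formed phenol or traces of acid may degrade the second alkoxyfuran before it cyclises.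
- **Fallback (sets out from epoxide 5, comes back at tetraphenol 19):** The arene is bought instead of made.
  - 1-Bromo-3,5-dimethoxy-2-methylbenzene F1 is converted with n-BuLi into the aryllithium. This is opened onto 5 with BF3·OEt2 to give (2S,3S)-3-(3,5-dimethoxy-2-methylphenyl)butan-2-ol F2.
  - Mitsunobu inversion with 4-nitrobenzoic acid gives (2R,3S)-3-(3,5-dimethoxy-2-methylphenyl)butan-2-yl 4-nitrobenzoate F3. K2CO3 in MeOH then gives (2R,3S)-3-(3,5-dimethoxy-2-methylphenyl)butan-2-ol F4.
  - BBr3 (CH2Cl2, −78 → 0 °C) frees 5-[(2S,3R)-3-hydroxybutan-2-yl]-4-methylbenzene-1,3-diol F5.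
  - An oxa-Pictet–Spengler reaction with dimethoxymethane 14 and catalytic p-TsOH closes the pyran at the only free position ortho to the side chain. This gives (3R,4S)-3,4,5-trimethylisochroman-6,8-diol F6.
  - Half an equivalent of aqueous formaldehyde with catalytic acid links two molecules of F6 through C7, the last free arene position, to give 19.

**Step 10.**
- **What may go wrong:** Hydride loss may also occur at the doubly benzylic bridge methylene, which is flanked by four free phenols. The second half is oxidised at nearly the same rate as the first, so selectivity for a single C1 may be poor.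
- **Fallback (sets out from 18, comes back at 20):** The order of oxidation and deprotection is reversed.
  - DDQ is applied to dibenzyl ether 18, in which two benzyloxy groups shield the bridge. Unreacted, singly oxidised and doubly oxidised material are robust ethers that separate easily.
  - This gives (3R,4S)-6-(benzyloxy)-7-{[(3R,4S)-6-(benzyloxy)-8-hydroxy-3,4,5-trimethylisochroman-7-yl]methyl}-3,4,5-trimethyl-3,4-dihydro-8H-isochromen-8-one F7.
  - Both benzyl groups are then removed without reduction by BCl3 and pentamethylbenzene (CH2Cl2, −78 °C). This should leave the quinone methide intact and give 20 directly.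

**Step 4.**
- **What may go wrong:** The electron-rich furan may act as a neighbouring group while the phosphine oxide departs, giving retention or scrambling through a bridged cation. E2 loss of the furylic hydrogen competes at this hindered centre.
- **Fallback (sets out from 9, comes back at 11, by-passing 10):** Inversion by substitution is replaced by oxidation and substrate-controlled reduction.
  - Dess–Martin periodinane with NaHCO3 gives (S)-3-[4-(benzyloxy)-3-methyl-5-(trimethylsilyl)furan-2-yl]butan-2-one F8. It is used at once and kept away from base so that the furylic centre does not enolise.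
  - LiBH(s-Bu)3 in THF at −78 °C should attack anti to the furyl group (Felkin–Anh control) and give the threo alcohol 11.

Further compounds
F1 | step 8 | 1-bromo-3,5-dimethoxy-2-methylbenzene (bought in) | COc1cc(Br)c(C)c(OC)c1
F2 | step 8 | (2S,3S)-3-(3,5-dimethoxy-2-methylphenyl)butan-2-ol | COc1cc(OC)c(C)c(c1)[C@H](C)[C@H](C)O
F3 | step 8 | (2R,3S)-3-(3,5-dimethoxy-2-methylphenyl)butan-2-yl 4-nitrobenzoate | COc1cc(OC)c(C)c(c1)[C@H](C)[C@@H](C)OC(=O)c2ccc(cc2)[N+](=O)[O-]
F4 | step 8 | (2R,3S)-3-(3,5-dimethoxy-2-methylphenyl)butan-2-ol | COc1cc(OC)c(C)c(c1)[C@H](C)[C@@H](C)O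
F5 | step 8 | 5-[(2S,3R)-3-hydroxybutan-2-yl]-4-methylbenzene-1,3-diol | Cc1c(O)cc(O)cc1[C@H](C)[C@@H](C)O
F6 | step 8 | (3R,4S)-3,4,5-trimethylisochroman-6,8-diol | c1c(O)c(C)c2c(c1O)CO[C@H](C)[C@H]2C
F7 | step 10 | (3R,4S)-6-(benzyloxy)-7-{[(3R,4S)-6-(benzyloxy)-8-hydroxy-3,4,5-trimethylisochroman-7-yl]methyl}-3,4,5-trimethyl-3,4-dihydro-8H-isochromen-8-one | CC1=C2C(=CO[C@H](C)[C@H]2C)C(=O)C(Cc2c(OCc3ccccc3)c(C)c3c(c2O)CO[C@H](C)[C@H]3C)=C1OCc4ccccc4
F8 | step 4 | (S)-3-[4-(benzyloxy)-3-methyl-5-(trimethylsilyl)furan-2-yl]butan-2-one | Cc1c(OCc2ccccc2)c([Si](C)(C)C)oc1[C@H](C)C(C)=O
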